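The easy step is one multiplication: the end reading of complex with one exchanged, times the charge. Amber at 13 mM and violet at 90 mM both read 30.0 % at 4.00 min, on the same ligand and schedule as the new flasks. So I carry the counted share, 30.0 %, the part of the charged starting complex found at the end as complex with one exchanged, bound forms included.

| flask | starting complex | incoming ligand | remark | time |
|---|---|---|---|---|
| amber | 13 mM (in portions, 2) | 40 mM | run made earlier; portions every 80 s |  |
| violet | 90 mM (in portions, 2) | 40 mM | run made earlier; portions every 80 s |  |
| winter | 10 mM (in portions, 2) | 40.0 mM | the portions of starting complex follow each other after 80 s, the first at the start | 4.0 min |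
| spring | 20 mM (in portions, 2) | 40.0 mM | the portions of starting complex follow each other after 80 s, the first at the start | 4.0 min |
| noon | 40 mM (in portions, 2) | 40.0 mM | the portions of starting complex follow each other after 80 s, the first at the start | 4.0 min |
| dusk | 80 mM (in portions, 2) | 40.0 mM | the portions of starting complex follow each other after 80 s, the first at the start | 4.0 min |

| run | time / min | complex with one exchanged / % |
|---|---|---|
| amber | 0.667 | 7.5 |
| amber | 1.33 | 11.1 |
| amber | 2.00 | 22.2 |
| amber | 2.50 | 26.0 |
| amber | 3.00 | 28.5 |
| amber | 4.00 | 30.0 |
| violet | 0.667 | 7.8 |
| violet | 1.33 | 11.9 |
| violet | 2.00 | 19.9 |
| violet | 2.50 | 24.3 |
| violet | 3.00 | 26.1 |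
| violet | 4.00 | 30.0 |

(scatter of a reading: 0.5 percentage points)
1. [complex with one exchanged] (only what is free in solution) at the end for winter, spring, noon, dusk, in this order
2. the course of these numbers from the first flask to the last (falls all the way / rises, then falls / rises all the way / falls, then rises / hardly changes)
- what was read earlier has a scatter of 0.5 percentage points, one standard deviation
- a reading or a percentage of complex with one exchanged counts all its forms, free or not
- the concentration of complex with one exchanged that is asked is that of its free form alone
- "hardly changes" means that all values lie within two and a half points (for a concentration: within two and a half percent of the largest)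

The maker of the forecast and I agree on that share, but we dispute what it means for the question, which asks for the free form. The forecast multiplies through and gets 3 mM, 6 mM, 12 mM and 24 mM, so its row rises all the way. Its words are “I therefore treat free as nearly total”.

I hold that the product is a count and not the free form: in winter 3.00 mM, in dusk 24.0 mM. My ground is in the early readings. Amber gains 7.5 % by 0.667 min, then 3.6 percentage points by 1.33 min, about half as much, although the reading then stood for just 15.0 % of the first portion. Violet shows about half as well at 90 mM, so in these readings the slowing does not grow with the charge; I take it as a hint, no more, that the product binds something in the flask.

I solve the two ends and join them. At the winter end, with little partner present, the free form should lie nearest the count. At the dusk end, the partner grows with the charge, so the free form should stop following it. I cannot put a figure on the binding, so I commit to the bend: the row stays under the count, and its rise stops before dusk.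

    starting complex + incoming ligand → leaving ligand + complex with one exchanged (k = 0.124 M⁻¹ s⁻¹)
    complex with one exchanged + incoming ligand → leaving ligand + complex with two exchanged (k = 0.404 M⁻¹ s⁻¹)
    starting complex + complex with one exchanged ⇌ idle adduct, settled at all times (K = 467 M⁻¹)

The flasks end at 1.11 mM, 1.63 mM, 1.94 mM and 1.62 mM, so the row rises, then falls, turning near 42 mM. With its bound forms counted, complex with one exchanged ends at 28.4 % in winter and 30.9 % in dusk, so the forecast's view holds for the count. Against share times charge, the free form is 37.0 % in winter and 6.75 % in dusk, where the idle adduct, that flask's resting state, holds 57.8 % of the charge.

The readings were generated by integration with made-up constants; noise was put on by code.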